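Ring B is disconnected at C5–C6 by reading C4 (the carbon that carries C18 and C19) and C8 (the carbon that carries the C17 methylene) as carbonyl carbons: C4(=O)–C5–C6–C7–C8(=O) is a 1,5-diketone. Ring B is therefore closed by an intramolecular Mukaiyama–Michael addition of a ring A silyl enol ether (C5) to a tethered vinyl ketone (C6). In one operation this forms C5–C6, delivers the two carbonyls differentiated (free C4 ketone, C7=C8 silyl enol ether) and places C5, and later C9, under thermodynamic control by the one catalytically set quaternary centre C10. The precursor is a monocyclic 3,3-disubstituted cyclohexanone silyl enol ether that already carries the whole side chain.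

Key step: step 9

Remark: atoms carry labdane numbers (ring A = C1–C5, C10; ring B = C5–C10; C17 = methylene on C8; C18 = α-methyl and C19 = ester carbon on C4; C20 = methyl on C10; side chain C11–C16); the target is taken as the (4S,5R,7S,9R,10R) enantiomer of the given SMILES, methyl 7β-acetoxy-15-hydroxylabda-8(17),13E-dien-19-oate.

Remark: C9 is created without control in step 5 and is carried as both epimers (SMILES without a C9 descriptor) through compounds 10–22; it is converged by equilibration in step 13.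

Step 1
Reactants: 1 hex-5-yn-2-one; 2 triethyl phosphonoacetate
Product: 3 ethyl (2E)-3-methylhept-2-en-6-ynoate
Conditions: NaH, THF, 0 °C → rt; minor Z isomer removed by chromatography
Reagents that add atoms: none
Why: Horner–Wadsworth–Emmons olefination of the methyl ketone should favour the E-enoate (ester trans to the larger CH2 substituent), which fixes the C13=C14 geometry of the side chain.

Step 2
Reactants: 3 ethyl (2E)-3-methylhept-2-en-6-ynoate
Product: 4 (2E)-3-methylhept-2-en-6-yn-1-ol
Conditions: i-Bu2AlH (2.2 equiv), CH2Cl2, −78 °C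
Reagents that add atoms: none
Why: 1,2-reduction of the conjugated ester by the aluminium hydride at low temperature should give the allylic alcohol without touching the alkyne or the alkene geometry.

Step 3
Reactants: 4 (2E)-3-methylhept-2-en-6-yn-1-ol
Product: 5 tert-butyl{[(2E)-3-methylhept-2-en-6-yn-1-yl]oxy}diphenylsilane
Conditions: TBDPSCl, imidazole, DMF, rt
Reagents that add atoms: tert-butyl(chloro)diphenylsilane CC(C)(C)[Si](Cl)(c1ccccc1)c1ccccc1
Why: imidazole-assisted silylation of the primary allylic alcohol gives a TBDPS ether that should survive alanes, boranes, hydrides, enolates and mild acid until step 17.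

Step 4
Reactants: 5 tert-butyl{[(2E)-3-methylhept-2-en-6-yn-1-yl]oxy}diphenylsilane; 6 3-methylcyclohex-2-en-1-one
Product: 9 (S)-configured TBS enol ether of 3-methyl-3-(1-alkylvinyl)cyclohexanone carrying the complete side chain, via alkenylalane 7 (not isolated), via aluminium enolate 8 (not isolated)
Conditions: i-Bu2AlH, NiCl2(dppp) (3 mol %), THF, 0 °C → rt; then 6, Cu(OTf)2 (5 mol %), chiral sulfonate-bearing imidazolinium salt (NHC precursor, 5 mol %), THF, −30 °C; then TBSOTf, −30 → 0 °C
Reagents that add atoms: tert-butyldimethylsilyl trifluoromethanesulfonate CC(C)(C)[Si](C)(C)OS(=O)(=O)C(F)(F)F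
Why: Ni-catalysed α-selective hydroalumination puts aluminium on the internal alkyne carbon, Cu/NHC-catalysed asymmetric conjugate addition of this 1,1-disubstituted alkenylalane to the β-methyl enone creates the quaternary centre C10 with the S configuration under catalyst control (ligand enantiomer chosen accordingly), and O-silylation of the aluminium enolate fixes the enol ether toward C5.

Step 5
Reactants: 9 TBS enol ether
Product: 11 primary alcohol at C8 (C9 epimers), via alkylborane 10 (not isolated)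
Conditions: 9-BBN, THF, rt → 50 °C; then 30% H2O2, aq NaOAc, 0 °C → rt
Reagents that add atoms: hydrogen peroxide OO
Why: anti-Markovnikov hydroboration–oxidation; 9-BBN should add to the terminal carbon of the 1,1-disubstituted C8=C9 alkene in preference to the hindered trisubstituted enol ether and side-chain alkenes, and the uncontrolled C9 centre is accepted because step 13 equilibrates it.

Step 6
Reactants: 11 primary alcohol
Product: 12 aldehyde at C8 (C9 epimers)
Conditions: Dess–Martin periodinane, NaHCO3, CH2Cl2, 0 °C → rt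
Reagents that add atoms: none
Why: buffered Dess–Martin oxidation of the primary alcohol to the aldehyde is compatible with the acid-sensitive silyl enol ether.

Step 7
Reactants: 12 aldehyde; 13 vinylmagnesium bromide
Product: 14 allylic alcohol (C8 and C9 epimers)
Conditions: THF, −78 °C; aq NH4Cl
Reagents that add atoms: none
Why: Grignard 1,2-addition to the aldehyde brings in C7 and C6, and the new carbinol centre C8 is oxidised away in step 8.

Step 8
Reactants: 14 allylic alcohol
Product: 15 vinyl ketone (C9 epimers)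
Conditions: Dess–Martin periodinane, NaHCO3, CH2Cl2, 0 °C
Reagents that add atoms: none
Why: Dess–Martin oxidation of the allylic alcohol gives the vinyl ketone that serves as the Michael acceptor.

Step 9
Reactants: 15 vinyl ketone
Product: 17 trans-fused bicyclic C4 ketone (5α-H; 10β-CH3; C9 epimers) carrying the C7=C8 TBS enol ether, via kinetic ring-closed ketone 16 (not isolated)
Conditions: HNTf2 (3 mol %), CH2Cl2 (high dilution), −78 → 0 °C; Et3N quench; then DBU, toluene, 60 °C
Reagents that add atoms: none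
Why: Catalytic HNTf2 is converted by the substrate into TBSNTf2, which silylates the enone oxygen; the ring A silyl enol ether then adds through C5 to the terminal carbon C6 of the activated vinyl ketone and the silyl group on the C4 oxocarbenium ion is handed on to the next enone, releasing the C4 ketone and the C7=C8 silyl enol ether (intramolecular Mukaiyama–Michael addition under silyl-transfer catalysis). Ring B closes in the 6-(enolexo)-endo-trig mode, which the unhindered CH nucleophile and CH2 acceptor terminus make favourable. C5 is the only stereocentre created; it is alpha to the C4 ketone, so the DBU treatment should equilibrate it to the trans-fused 5α-H isomer, the controlling element being the fixed quaternary C10, whose axial methyl group meets no 1,3-diaxial hydrogen at the sp2 carbons C4 and C8. The step needs regiocontrol of the nucleophile and differentiation of the two carbonyl groups that it sets in a 1,5-relationship: the enol ether installed in step 4 can only react at C5, and silyl transfer leaves C8 masked while C4 stays free for steps 10 to 12. C9 is untouched and stays epimeric until step 13.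

Step 10
Reactants: 17 trans-fused C4 ketone
Product: 19 Δ3 enol triflate at C4 (C9 epimers), via potassium enolate 18 (not isolated)
Conditions: KN(SiMe3)2, THF, −78 °C; then PhNTf2, −78 → 0 °C
Reagents that add atoms: N-phenylbis(trifluoromethanesulfonimide) O=S(=O)(N(c1ccccc1)S(=O)(=O)C(F)(F)F)C(F)(F)F
Why: kinetic deprotonation takes the C3 methylene in preference to the ring-fusion C5–H, and O-triflation of the enolate gives the Δ3 enol triflate without disturbing the silyl enol ether.

Step 11
Reactants: 19 enol triflate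
Product: 20 α,β-unsaturated methyl ester (C19 on C4; Δ3; C9 epimers)
Conditions: Pd(OAc)2 (5 mol %), PPh3 (10 mol %), CO (1 atm), MeOH, Et3N, DMF, 40 °C
Reagents that add atoms: carbon monoxide [C-]#[O+]; methanol CO
Why: Pd-catalysed methoxycarbonylation of the vinyl triflate (oxidative addition, CO insertion, methanolysis) installs C19 as the conjugated methyl ester.

Step 12
Reactants: 20 unsaturated ester
Product: 22 saturated ester with quaternary C4 (4α-CH3; 4β-CO2CH3; C9 epimers), via lithium ester enolate 21 (not isolated)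
Conditions: LiBH(s-Bu)3, THF, −78 °C; then MeI, DMPU, −78 → 0 °C
Reagents that add atoms: iodomethane CI
Why: conjugate hydride addition to C3 gives the exocyclic ester enolate, which MeI should alkylate from the equatorial α face, anti to the axial C10 methyl group, so that C4 carries α-CH3 (C18) and axial β-CO2CH3 (C19) (conjugate reduction–enolate alkylation).

Step 13
Reactants: 22 ester with C7=C8 TBS enol ether
Product: 23 8-ketone with the side chain equatorial (9α-H)
Conditions: NaOMe (0.5 equiv), MeOH–THF, rt → 40 °C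
Reagents that add atoms: none
Why: methoxide cleaves the silyl enol ether and reversible enolisation of the liberated 8-ketone toward C9 should converge both epimers on the isomer with the equatorial side chain, while C4, C5 and C10 cannot epimerise.

Step 14
Reactants: 23 8-ketone
Product: 25 7α-hydroxy-8-ketone, via potassium enolate 24 (not isolated)
Conditions: KN(SiMe3)2 (1.05 equiv), THF, −78 °C; then 2-(benzenesulfonyl)-3-phenyloxaziridine, −78 °C; AcOH quench
Reagents that add atoms: 2-(benzenesulfonyl)-3-phenyloxaziridine O=S(=O)(c1ccccc1)N1OC1c1ccccc1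
Why: kinetic enolisation takes the C7 methylene (C9–H is tertiary and neopentyl, the C19 ester has no α-hydrogen) and the oxaziridine should transfer oxygen axially to the α face, anti to the C10 methyl group, giving the 7α-alcohol (enolate hydroxylation).

Step 15
Reactants: 25 7α-hydroxy-8-ketone
Product: 26 7α-hydroxy-8(17)-ene
Conditions: Zn, CH2Br2, TiCl4, THF–CH2Cl2, 0 °C → rt
Reagents that add atoms: dibromomethane BrCBr
Why: the non-basic titanium methylidene reagent (Takai–Lombardo methylenation) should convert the hindered, enolisable 8-ketone into the C8=C17 methylene without epimerising C7 or C9.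

Step 16
Reactants: 26 7α-hydroxy-8(17)-ene
Product: 27 7β-acetate (C15 TBDPS ether of the target)
Conditions: AcOH, PPh3, DIAD, toluene, 0 °C → rt
Reagents that add atoms: acetic acid CC(=O)O
Why: Mitsunobu esterification displaces the activated axial allylic 7α-oxyphosphonium group by SN2 with inversion, giving the equatorial 7β-acetate directly.

Step 17
Reactants: 27 TBDPS ether
Product: 28 methyl 7β-acetoxy-15-hydroxylabda-8(17),13E-dien-19-oate (target)
Conditions: Bu4NF, AcOH, THF, 0 °C → rt
Reagents that add atoms: none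
Why: fluoride cleaves the primary TBDPS ether, and AcOH buffering should keep the C7 acetate and the hindered C19 ester intact.

Compound list
1 | hex-5-yn-2-one | CC(=O)CCC#C | starting material
2 | triethyl phosphonoacetate | CCOC(=O)CP(=O)(OCC)OCC | starting material
3 | ethyl (2E)-3-methylhept-2-en-6-ynoate | C#CCC/C(C)=C/C(=O)OCC | intermediate
4 | (2E)-3-methylhept-2-en-6-yn-1-ol | C#CCC/C(C)=C/CO | intermediate
5 | tert-butyl{[(2E)-3-methylhept-2-en-6-yn-1-yl]oxy}diphenylsilane | C#CCC/C(C)=C/CO[Si](c1ccccc1)(c1ccccc1)C(C)(C)C | intermediate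
6 | 3-methylcyclohex-2-en-1-one | CC1=CC(=O)CCC1 | starting material
7 | {(5E)-7-[(tert-butyldiphenylsilyl)oxy]-5-methylhepta-1,5-dien-2-yl}diisobutylalane (not isolated) | C=C(CC/C(C)=C/CO[Si](c1ccccc1)(c1ccccc1)C(C)(C)C)[Al](CC(C)C)CC(C)C | intermediate
8 | diisobutylaluminium enolate (O on C4, C4=C5) of the (S)-conjugate adduct (not isolated) | C=C(CC/C(C)=C/CO[Si](c1ccccc1)(c1ccccc1)C(C)(C)C)[C@@]1(C)CCCC(O[Al](CC(C)C)CC(C)C)=C1 | intermediate
9 | tert-butyl{[(3S)-3-{(5E)-7-[(tert-butyldiphenylsilyl)oxy]-5-methylhepta-1,5-dien-2-yl}-3-methylcyclohex-1-en-1-yl]oxy}dimethylsilane | C=C(CC/C(C)=C/CO[Si](c1ccccc1)(c1ccccc1)C(C)(C)C)[C@@]1(C)CCCC(O[Si](C)(C)C(C)(C)C)=C1 | intermediate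
10 | B-alkyl-9-borabicyclo[3.3.1]nonane from 9, boron on C8, C9 epimers (not isolated) | C(B1C2CCCC1CCC2)C(CC/C(C)=C/CO[Si](c1ccccc1)(c1ccccc1)C(C)(C)C)[C@@]1(C)CCCC(O[Si](C)(C)C(C)(C)C)=C1 | intermediate
11 | (5E)-2-[3-(tert-butyldimethylsilyloxy)-1-methylcyclohex-2-en-1-yl]-7-(tert-butyldiphenylsilyloxy)-5-methylhept-5-en-1-ol, ring quaternary carbon as in 9, C9 epimers | OCC(CC/C(C)=C/CO[Si](c1ccccc1)(c1ccccc1)C(C)(C)C)[C@@]1(C)CCCC(O[Si](C)(C)C(C)(C)C)=C1 | intermediate
12 | (5E)-2-[3-(tert-butyldimethylsilyloxy)-1-methylcyclohex-2-en-1-yl]-7-(tert-butyldiphenylsilyloxy)-5-methylhept-5-enal, C9 epimers | O=CC(CC/C(C)=C/CO[Si](c1ccccc1)(c1ccccc1)C(C)(C)C)[C@@]1(C)CCCC(O[Si](C)(C)C(C)(C)C)=C1 | intermediate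
13 | vinylmagnesium bromide | C=C[Mg]Br | starting material
14 | (7E)-4-[3-(tert-butyldimethylsilyloxy)-1-methylcyclohex-2-en-1-yl]-9-(tert-butyldiphenylsilyloxy)-7-methylnona-1,7-dien-3-ol, C8 and C9 epimers | C=CC(O)C(CC/C(C)=C/CO[Si](c1ccccc1)(c1ccccc1)C(C)(C)C)[C@@]1(C)CCCC(O[Si](C)(C)C(C)(C)C)=C1 | intermediate
15 | (7E)-4-[3-(tert-butyldimethylsilyloxy)-1-methylcyclohex-2-en-1-yl]-9-(tert-butyldiphenylsilyloxy)-7-methylnona-1,7-dien-3-one, C9 epimers | C=CC(=O)C(CC/C(C)=C/CO[Si](c1ccccc1)(c1ccccc1)C(C)(C)C)[C@@]1(C)CCCC(O[Si](C)(C)C(C)(C)C)=C1 | intermediate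
16 | 8-(tert-butyldimethylsilyloxy)-15-(tert-butyldiphenylsilyloxy)-17,18,19-trinorlabda-7,13E-dien-4-one as formed, 10β-CH3, C5 and C9 epimers (not isolated) | CC(C)(C)[Si](C)(C)OC1=CCC2[C@](C)(CCCC2=O)C1CC/C(C)=C/CO[Si](c1ccccc1)(c1ccccc1)C(C)(C)C | intermediate
17 | 8-(tert-butyldimethylsilyloxy)-15-(tert-butyldiphenylsilyloxy)-17,18,19-trinorlabda-7,13E-dien-4-one, 5α-H, 10β-CH3, C9 epimers | CC(C)(C)[Si](C)(C)OC1=CC[C@@H]2[C@](C)(CCCC2=O)C1CC/C(C)=C/CO[Si](c1ccccc1)(c1ccccc1)C(C)(C)C | intermediate
18 | potassium 3-en-4-olate of 17 (not isolated) | CC(C)(C)[Si](C)(C)OC1=CC[C@@H]2[C@](C)(CCC=C2[O-])C1CC/C(C)=C/CO[Si](c1ccccc1)(c1ccccc1)C(C)(C)C.[K+] | intermediate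
19 | 8-(tert-butyldimethylsilyloxy)-15-(tert-butyldiphenylsilyloxy)-17,18,19-trinorlabda-3,7,13E-trien-4-yl trifluoromethanesulfonate, 5α-H, C9 epimers | CC(C)(C)[Si](C)(C)OC1=CC[C@@H]2[C@](C)(CCC=C2OS(=O)(=O)C(F)(F)F)C1CC/C(C)=C/CO[Si](c1ccccc1)(c1ccccc1)C(C)(C)C | intermediate
20 | methyl 8-(tert-butyldimethylsilyloxy)-15-(tert-butyldiphenylsilyloxy)-17,18-dinorlabda-3,7,13E-trien-19-oate, 5α-H, C9 epimers | CC(C)(C)[Si](C)(C)OC1=CC[C@@H]2[C@](C)(CCC=C2C(=O)OC)C1CC/C(C)=C/CO[Si](c1ccccc1)(c1ccccc1)C(C)(C)C | intermediate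
21 | lithium ester enolate (C4=C19) from conjugate reduction of 20 (not isolated) | CC(C)(C)[Si](C)(C)OC1=CC[C@@H]2[C@](C)(CCCC2=C(OC)O[Li])C1CC/C(C)=C/CO[Si](c1ccccc1)(c1ccccc1)C(C)(C)C | intermediate
22 | methyl 8-(tert-butyldimethylsilyloxy)-15-(tert-butyldiphenylsilyloxy)-17-norlabda-7,13E-dien-19-oate, 4α-CH3, 4β-CO2CH3, 5α-H, C9 epimers | CC(C)(C)[Si](C)(C)OC1=CC[C@@H]2[C@](C)(CCC[C@]2(C)C(=O)OC)C1CC/C(C)=C/CO[Si](c1ccccc1)(c1ccccc1)C(C)(C)C | intermediate
23 | methyl 15-(tert-butyldiphenylsilyloxy)-8-oxo-17-norlabd-13E-en-19-oate, 5α-H, 9α-H | O=C1CC[C@@H]2[C@](C)(CCC[C@]2(C)C(=O)OC)[C@H]1CC/C(C)=C/CO[Si](c1ccccc1)(c1ccccc1)C(C)(C)C | intermediate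
24 | potassium 7-en-8-olate of 23 (not isolated) | [K+].[O-]C1=CC[C@@H]2[C@](C)(CCC[C@]2(C)C(=O)OC)[C@H]1CC/C(C)=C/CO[Si](c1ccccc1)(c1ccccc1)C(C)(C)C | intermediate
25 | methyl 15-(tert-butyldiphenylsilyloxy)-7α-hydroxy-8-oxo-17-norlabd-13E-en-19-oate | O=C1[C@H](O)C[C@@H]2[C@](C)(CCC[C@]2(C)C(=O)OC)[C@H]1CC/C(C)=C/CO[Si](c1ccccc1)(c1ccccc1)C(C)(C)C | intermediate
26 | methyl 15-(tert-butyldiphenylsilyloxy)-7α-hydroxylabda-8(17),13E-dien-19-oate | C=C1[C@H](O)C[C@@H]2[C@](C)(CCC[C@]2(C)C(=O)OC)[C@H]1CC/C(C)=C/CO[Si](c1ccccc1)(c1ccccc1)C(C)(C)C | intermediate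
27 | methyl 7β-acetoxy-15-(tert-butyldiphenylsilyloxy)labda-8(17),13E-dien-19-oate | C=C1[C@@H](OC(C)=O)C[C@@H]2[C@](C)(CCC[C@]2(C)C(=O)OC)[C@H]1CC/C(C)=C/CO[Si](c1ccccc1)(c1ccccc1)C(C)(C)C | intermediate
28 | methyl 7β-acetoxy-15-hydroxylabda-8(17),13E-dien-19-oate, (4S,5R,7S,9R,10R) | C=C1[C@@H](OC(C)=O)C[C@@H]2[C@](C)(CCC[C@]2(C)C(=O)OC)[C@H]1CC/C(C)=C/CO | target

Total step count: 17. Longest linear sequence: 17 steps (1 → 28); compounds 2, 6 and 13 and all reagents are purchased.

Steps most likely to fail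

Step 4. The hydroalumination may give incomplete internal (α) regiocontrol, the alkenyl transfer may proceed with insufficient enantioselectivity, or the aluminium enolate may be lost before O-silylation. The fallback adds the methyl group last. From 5, bromoboration with B-bromo-9-borabicyclo[3.3.1]nonane followed by protonolysis with AcOH would give the 2-bromo-1-alkene F1. Bromine–lithium exchange (t-BuLi, −78 °C), addition to 3-ethoxycyclohex-2-en-1-one and dilute acid work-up (Stork–Danheiser sequence) would give the 3-alkenylcyclohexenone F2. Cu-catalysed, ligand-controlled 1,4-selective asymmetric conjugate addition of MeMgBr (Cu(OTf)2, chiral NHC ligand) and silylation of the magnesium enolate with TBSOTf return to 9.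

Step 9. The acid may protodesilylate or isomerise the enol ether, the silyl oxocarbenium intermediate may be diverted into Michael–aldol (cyclobutane) closure or the enone into oligomers, and the C5 equilibrium may not lie far enough on the trans side. The fallback closes ring B through the same C5–C6 bond by enolate alkylation, with C8 kept at the alcohol level. From 14, silylation (TBSOTf, 2,6-lutidine) would give the C8 silyl ether F3. 9-BBN then H2O2 would give the primary C6 alcohol F4, and I2, PPh3, imidazole the iodide F5. Fluoride (tris(dimethylamino)sulfonium difluorotrimethylsilicate) unmasks the C5 enolate, which closes ring B by 6-exo-tet alkylation; DBU equilibration would give the trans-fused ketone F6. The conditions of steps 10 to 12 would then give the enol triflate F7, the unsaturated ester F8 and the C4-methylated ester F9. HF·pyridine removes the secondary TBS group to give the C8 alcohol F10. Dess–Martin oxidation followed by NaOMe in MeOH returns to 23.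

Step 16. Acetate may attack C17 (SN2′) or the activated alcohol may eliminate to the diene instead of undergoing clean inversion. The fallback inverts C7 by oxidation and reduction. From 26, MnO2 would give the 7-oxo-8(17)-ene F11. NaBH4 with CeCl3·7H2O in MeOH at −78 °C should deliver hydride axially from the α face to give the 7β-alcohol F12. Ac2O, pyridine and DMAP return to 27.

Further compounds
F1 | step 4 | tert-butyl{[(2E)-6-bromo-3-methylhepta-2,6-dien-1-yl]oxy}diphenylsilane | C=C(Br)CC/C(C)=C/CO[Si](c1ccccc1)(c1ccccc1)C(C)(C)C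
F2 | step 4 | 3-{(5E)-7-[(tert-butyldiphenylsilyl)oxy]-5-methylhepta-1,5-dien-2-yl}cyclohex-2-en-1-one | O=C1C=C(CCC1)C(=C)CC/C(C)=C/CO[Si](c1ccccc1)(c1ccccc1)C(C)(C)C
F3 | step 9 | C8 TBS ether of 14 (C8 and C9 epimers) | C=CC(O[Si](C)(C)C(C)(C)C)C(CC/C(C)=C/CO[Si](c1ccccc1)(c1ccccc1)C(C)(C)C)[C@@]1(C)CCCC(O[Si](C)(C)C(C)(C)C)=C1
F4 | step 9 | primary C6 alcohol from hydroboration of F3 | OCCC(O[Si](C)(C)C(C)(C)C)C(CC/C(C)=C/CO[Si](c1ccccc1)(c1ccccc1)C(C)(C)C)[C@@]1(C)CCCC(O[Si](C)(C)C(C)(C)C)=C1
F5 | step 9 | primary C6 iodide from F4 | ICCC(O[Si](C)(C)C(C)(C)C)C(CC/C(C)=C/CO[Si](c1ccccc1)(c1ccccc1)C(C)(C)C)[C@@]1(C)CCCC(O[Si](C)(C)C(C)(C)C)=C1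
F6 | step 9 | 8-(tert-butyldimethylsilyloxy)-15-(tert-butyldiphenylsilyloxy)-17,18,19-trinorlabd-13E-en-4-one, 5α-H, C8 and C9 epimers | CC(C)(C)[Si](C)(C)OC1CC[C@@H]2[C@](C)(CCCC2=O)C1CC/C(C)=C/CO[Si](c1ccccc1)(c1ccccc1)C(C)(C)C
F7 | step 9 | Δ3 enol triflate of F6 | CC(C)(C)[Si](C)(C)OC1CC[C@@H]2[C@](C)(CCC=C2OS(=O)(=O)C(F)(F)F)C1CC/C(C)=C/CO[Si](c1ccccc1)(c1ccccc1)C(C)(C)C
F8 | step 9 | methyl 8-(tert-butyldimethylsilyloxy)-15-(tert-butyldiphenylsilyloxy)-17,18-dinorlabda-3,13E-dien-19-oate | CC(C)(C)[Si](C)(C)OC1CC[C@@H]2[C@](C)(CCC=C2C(=O)OC)C1CC/C(C)=C/CO[Si](c1ccccc1)(c1ccccc1)C(C)(C)C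
F9 | step 9 | methyl 8-(tert-butyldimethylsilyloxy)-15-(tert-butyldiphenylsilyloxy)-17-norlabd-13E-en-19-oate, 4α-CH3, 4β-CO2CH3 | CC(C)(C)[Si](C)(C)OC1CC[C@@H]2[C@](C)(CCC[C@]2(C)C(=O)OC)C1CC/C(C)=C/CO[Si](c1ccccc1)(c1ccccc1)C(C)(C)C
F10 | step 9 | methyl 15-(tert-butyldiphenylsilyloxy)-8-hydroxy-17-norlabd-13E-en-19-oate, C8 and C9 epimers | OC1CC[C@@H]2[C@](C)(CCC[C@]2(C)C(=O)OC)C1CC/C(C)=C/CO[Si](c1ccccc1)(c1ccccc1)C(C)(C)C
F11 | step 16 | methyl 15-(tert-butyldiphenylsilyloxy)-7-oxolabda-8(17),13E-dien-19-oate | C=C1C(=O)C[C@@H]2[C@](C)(CCC[C@]2(C)C(=O)OC)[C@H]1CC/C(C)=C/CO[Si](c1ccccc1)(c1ccccc1)C(C)(C)C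
F12 | step 16 | methyl 15-(tert-butyldiphenylsilyloxy)-7β-hydroxylabda-8(17),13E-dien-19-oate | C=C1[C@@H](O)C[C@@H]2[C@](C)(CCC[C@]2(C)C(=O)OC)[C@H]1CC/C(C)=C/CO[Si](c1ccccc1)(c1ccccc1)C(C)(C)C
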